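**Retrosynthetic overview**
- The target is reached by hydrogenolysis of the catechol dibenzyl ether of the trans-lactone. The lactone C–O bond comes from a γ-hydroxy acid, itself from ozonolysis and reduction of the E-propenyl group (a masked CH2OH) of a 2,3-disubstituted hex-4-enoic acid.
- Strategic feature: the C3–C4 bond of the γ-butyrolactone ring (the lignan C8–C8' bond) joins both stereocentres, each carrying an arylmethyl group, and sits between the C2 carbonyl carbon and the C5 OCH2 carbon. It is disconnected as the sigma bond made in an Ireland–Claisen rearrangement of an (R,E)-allylic 3-arylpropanoate; C3 is epimerisable and the trans lactone is the thermodynamic isomer.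
- The (R,E)-allylic alcohol comes from (R)-but-3-yn-2-ol and 3,4-bis(benzyloxy)benzyl bromide by alkyne–benzyl coupling and trans-hydroalumination. The acyl part is bought 3-(3,4-dimethoxyphenyl)propanoic acid.
- Ring order: both benzene rings are bought; the γ-lactone is the only ring made and is closed after the rearrangement.

Key step: step 6

Remark on the chemistry: the benzyl-bearing carbon on the catechol side is S in the hexenoic acid and R in the lactones only because the CIP ranking of its neighbours changes when propenyl becomes OCH2 (no bond to it is broken after the rearrangement); (R)-but-3-yn-2-ol is assumed to be bought in high enantiomeric purity.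

**Step 1**
Reactants: 1 3,4-bis(benzyloxy)benzaldehyde
Product: 2 [3,4-bis(benzyloxy)phenyl]methanol
Conditions: NaBH4, MeOH/THF, 0 °C to rt
Reagents that add atoms: none
Why: Borohydride reduction of an aryl aldehyde to the benzylic alcohol, which leaves the benzyl ethers untouched.

**Step 2**
Reactants: 2 [3,4-bis(benzyloxy)phenyl]methanol
Product: 3 3,4-bis(benzyloxy)benzyl bromide
Conditions: PBr3, CH2Cl2, 0 °C; used promptly
Reagents that add atoms: phosphorus tribromide, BrP(Br)Br
Why: Bromination of an electron-rich benzylic alcohol through its phosphite ester and bromide displacement, run cold because the product is a labile, activated bromide.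

**Step 3**
Reactants: 3 3,4-bis(benzyloxy)benzyl bromide; 4 (R)-but-3-yn-2-ol
Product: 5 (R)-5-[3,4-bis(benzyloxy)phenyl]pent-3-yn-2-ol
Conditions: CuI (cat.), NaI (cat.), Cs2CO3, degassed MeCN, rt, Ar
Reagents that add atoms: none
Why: Copper-catalysed sp–sp3 coupling in which the copper acetylide formed under carbonate base displaces the activated benzylic halide, while the free secondary hydroxyl and its (R) centre are not involved.

**Step 4**
Reactants: 5 (R)-5-[3,4-bis(benzyloxy)phenyl]pent-3-yn-2-ol
Product: 6 (R,E)-5-[3,4-bis(benzyloxy)phenyl]pent-3-en-2-ol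
Conditions: NaAlH2(OCH2CH2OMe)2 (Red-Al), THF, 0 °C to rt; aq. potassium sodium tartrate
Reagents that add atoms: none
Why: Alkoxide-directed trans-hydroalumination of a propargylic alcohol followed by protonation of the vinyl–aluminium bond should give only the E-alkene and does not touch the carbinol centre.

**Step 5**
Reactants: 6 (R,E)-5-[3,4-bis(benzyloxy)phenyl]pent-3-en-2-ol; 7 3-(3,4-dimethoxyphenyl)propanoic acid
Product: 8 (R,E)-5-[3,4-bis(benzyloxy)phenyl]pent-3-en-2-yl 3-(3,4-dimethoxyphenyl)propanoate
Conditions: DCC, DMAP (cat.), CH2Cl2, 0 °C to rt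
Reagents that add atoms: none
Why: Steglich esterification activates the acid and not the alcohol, so the carbinol C–O bond is never broken and the (R) configuration is retained.

**Step 6**
Reactants: 8 (R,E)-5-[3,4-bis(benzyloxy)phenyl]pent-3-en-2-yl 3-(3,4-dimethoxyphenyl)propanoate
Product: 11 (2R,3S,E)-3-[3,4-bis(benzyloxy)benzyl]-2-(3,4-dimethoxybenzyl)hex-4-enoic acid, via Z-silyl ketene acetal 9 (not isolated), via TBS ester 10 (not isolated)
Conditions: LiN(iPr)2, THF/DMPU, −78 °C; TBSCl, −78 °C to rt, then 50 °C; 1 M HCl work-up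
Reagents that add atoms: tert-butyldimethylsilyl chloride, CC(C)(C)[Si](C)(C)Cl (its silyl group is carried only by intermediates 9 and 10 and is lost on work-up; none remains in acid 11)
Why: Ireland–Claisen rearrangement: LiN(iPr)2 in THF/DMPU deprotonates the only enolisable CH2 of 8 and O-silylation should give mainly the (Z)-silyl ketene acetal 9 (ArCH2 cis to OSi), which on warming undergoes a concerted suprafacial [3,3]-sigmatropic shift through a six-membered chair, forming the Cα–Cβ (lignan C8–C8') sigma bond between the two benzyl-bearing carbons while the carbinol C–O bond breaks to give silyl ester 10, hydrolysed on work-up. The closest known reaction type is the ester-enolate Claisen rearrangement of esters of enantioenriched secondary (E)-allylic alcohols with 1,3-chirality transfer. No ring is closed in this step, the six-membered array being only the transition state, and the lactone is closed later. C3 of 11 is controlled by the (R)-carbinol centre and the E-alkene: with the carbinol methyl pseudo-equatorial the ketene acetal is delivered to one face of the allyl terminus, which should give 3S (4R in the lactone) and an E-propenyl group while the original stereocentre is consumed. C2 is controlled by the ketene acetal geometry, the Z isomer leading through the chair to 2R (the syn acid, hence the trans lactone). The step therefore needs facial selectivity at the allyl terminus, secured by the small methyl group that would suffer a 1,3-diaxial clash with the OSi-bearing carbon if axial, whereas any shortfall in enolate geometry or in chair over boat preference affects only C2, which is corrected by the later epimerisation.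

**Step 7**
Reactants: 11 (2R,3S,E)-3-[3,4-bis(benzyloxy)benzyl]-2-(3,4-dimethoxybenzyl)hex-4-enoic acid
Product: 14 (4R)-4-[3,4-bis(benzyloxy)benzyl]-3-(3,4-dimethoxybenzyl)dihydrofuran-2(3H)-one (C3 epimers; trans expected as major), via secondary ozonide 12 (not isolated), via hydroxy acid 13 (not isolated)
Conditions: O3, CH2Cl2, −78 °C (Sudan Red 7B end point); MeOH, NaBH4, −78 to 0 °C; 1 M HCl, then p-TsOH (cat.), CH2Cl2, rt
Reagents that add atoms: ozone, O=[O+][O-]
Why: Ozonolysis with reductive work-up followed by lactonisation, in which the isolated propenyl alkene should react with ozone well before the alkoxyarenes (the dye marks the end point), borohydride takes the peroxidic product straight to the primary alcohol so that no α-chiral aldehyde persists, and the γ-hydroxy acid closes by 5-exo-trig acyl substitution under acid, leaving C4 untouched and C3 as delivered by step 6.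

**Step 8**
Reactants: 14 (4R)-4-[3,4-bis(benzyloxy)benzyl]-3-(3,4-dimethoxybenzyl)dihydrofuran-2(3H)-one (C3 epimers)
Product: 15 (3R,4R)-4-[3,4-bis(benzyloxy)benzyl]-3-(3,4-dimethoxybenzyl)dihydrofuran-2(3H)-one (trans)
Conditions: DBU, toluene, 80 °C
Reagents that add atoms: none
Why: Base-mediated epimerisation through the lactone enolate equilibrates only the acidic C3 position, so any cis isomer should converge on the thermodynamically preferred trans-3,4-dibenzyl lactone while the non-acidic C4 centre keeps its configuration.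

**Step 9**
Reactants: 15 (3R,4R)-4-[3,4-bis(benzyloxy)benzyl]-3-(3,4-dimethoxybenzyl)dihydrofuran-2(3H)-one
Product: 16 (3R,4R)-4-(3,4-dihydroxybenzyl)-3-(3,4-dimethoxybenzyl)dihydrofuran-2(3H)-one (target CNP0119683.1)
Conditions: H2 (1 atm), 10% Pd/C, EtOAc/MeOH, rt; handled under Ar
Reagents that add atoms: none
Why: Catalytic hydrogenolysis cleaves both aryl benzyl ethers under neutral conditions that leave the lactone, the methyl ethers and both stereocentres unchanged.

**Compound list**
1 | 3,4-bis(benzyloxy)benzaldehyde | O=Cc1ccc(OCc2ccccc2)c(OCc2ccccc2)c1 | starting material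
2 | [3,4-bis(benzyloxy)phenyl]methanol | OCc1ccc(OCc2ccccc2)c(OCc2ccccc2)c1 | intermediate
3 | 3,4-bis(benzyloxy)benzyl bromide | BrCc1ccc(OCc2ccccc2)c(OCc2ccccc2)c1 | intermediate
4 | (R)-but-3-yn-2-ol | C[C@@H](O)C#C | starting material
5 | (R)-5-[3,4-bis(benzyloxy)phenyl]pent-3-yn-2-ol | C[C@@H](O)C#CCc1ccc(OCc2ccccc2)c(OCc2ccccc2)c1 | intermediate
6 | (R,E)-5-[3,4-bis(benzyloxy)phenyl]pent-3-en-2-ol | C[C@@H](O)/C=C/Cc1ccc(OCc2ccccc2)c(OCc2ccccc2)c1 | intermediate
7 | 3-(3,4-dimethoxyphenyl)propanoic acid | COc1ccc(CCC(=O)O)cc1OC | starting material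
8 | (R,E)-5-[3,4-bis(benzyloxy)phenyl]pent-3-en-2-yl 3-(3,4-dimethoxyphenyl)propanoate | C[C@@H](OC(=O)CCc1ccc(OC)c(OC)c1)/C=C/Cc1ccc(OCc2ccccc2)c(OCc2ccccc2)c1 | intermediate
9 | (Z)-O-tert-butyldimethylsilyl ketene acetal of ester 8 (ArCH2 cis to OSi) | C[C@@H](O/C(O[Si](C)(C)C(C)(C)C)=C/Cc1ccc(OC)c(OC)c1)/C=C/Cc1ccc(OCc2ccccc2)c(OCc2ccccc2)c1 | intermediate (not isolated)
10 | tert-butyldimethylsilyl (2R,3S,E)-3-[3,4-bis(benzyloxy)benzyl]-2-(3,4-dimethoxybenzyl)hex-4-enoate | C/C=C/[C@H](Cc1ccc(OCc2ccccc2)c(OCc2ccccc2)c1)[C@@H](Cc1ccc(OC)c(OC)c1)C(=O)O[Si](C)(C)C(C)(C)C | intermediate (not isolated)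
11 | (2R,3S,E)-3-[3,4-bis(benzyloxy)benzyl]-2-(3,4-dimethoxybenzyl)hex-4-enoic acid | C/C=C/[C@H](Cc1ccc(OCc2ccccc2)c(OCc2ccccc2)c1)[C@@H](Cc1ccc(OC)c(OC)c1)C(=O)O | intermediate
12 | (2R,3R)-3-[3,4-bis(benzyloxy)benzyl]-2-(3,4-dimethoxybenzyl)-3-(5-methyl-1,2,4-trioxolan-3-yl)propanoic acid (secondary ozonide) | CC1OC(OO1)[C@H](Cc1ccc(OCc2ccccc2)c(OCc2ccccc2)c1)[C@@H](Cc1ccc(OC)c(OC)c1)C(=O)O | intermediate (not isolated)
13 | (2R,3R)-3-[3,4-bis(benzyloxy)benzyl]-2-(3,4-dimethoxybenzyl)-4-hydroxybutanoic acid | OC[C@H](Cc1ccc(OCc2ccccc2)c(OCc2ccccc2)c1)[C@@H](Cc1ccc(OC)c(OC)c1)C(=O)O | intermediate (not isolated)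
14 | (4R)-4-[3,4-bis(benzyloxy)benzyl]-3-(3,4-dimethoxybenzyl)dihydrofuran-2(3H)-one, C3 epimers | COc1ccc(CC2C(=O)OC[C@@H]2Cc2ccc(OCc3ccccc3)c(OCc3ccccc3)c2)cc1OC | intermediate
15 | (3R,4R)-4-[3,4-bis(benzyloxy)benzyl]-3-(3,4-dimethoxybenzyl)dihydrofuran-2(3H)-one | COc1ccc(C[C@H]2C(=O)OC[C@@H]2Cc2ccc(OCc3ccccc3)c(OCc3ccccc3)c2)cc1OC | intermediate
16 | (3R,4R)-4-(3,4-dihydroxybenzyl)-3-(3,4-dimethoxybenzyl)dihydrofuran-2(3H)-one | COc1ccc(C[C@H]2C(=O)OC[C@@H]2Cc2ccc(O)c(O)c2)cc1OC | target

**Totals**
Total step count: 9. Longest linear sequence: 9 steps (1 to 16); compounds 4 and 7 are bought and enter directly.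

**Steps most likely to fail**

Step 6. The ester enolate may form incompletely or fragment before silylation, or a competing transition state with the carbinol methyl axial may erode the 1,3-chirality transfer, lowering conversion into the rearranged acid or its enantiomeric purity. The fallback keeps the same sigmatropic bond formation but avoids enolate chemistry; it sets out from 6 and returns at 15. Alcohol 6 is heated with triethyl orthoacetate and catalytic propanoic acid (Johnson–Claisen rearrangement), which should give ethyl (R,E)-3-[3,4-bis(benzyloxy)benzyl]hex-4-enoate F1 through the same chair. Ozonolysis with NaBH4 work-up then gives ethyl (R)-3-[3,4-bis(benzyloxy)benzyl]-4-hydroxybutanoate F2, which lactonises under acid to (R)-4-[3,4-bis(benzyloxy)benzyl]dihydrofuran-2(3H)-one F3. Deprotonation of this lactone with LiN(SiMe3)2 in THF at −78 °C and alkylation with bought 3,4-dimethoxybenzyl bromide, which enters anti to the C4 substituent, should give trans-lactone 15 directly.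

Step 3. Carbonate base may isomerise the benzylic alkyne to the aryl allene, the alkyne may homocouple oxidatively, or the hydroxyl may be benzylated. The fallback replaces the catalytic coupling of the free alcohol by a stoichiometric acetylide alkylation of a protected alkyne; it sets out from 4 (with 3) and returns at 5. Alcohol 4 is silylated (TBSCl, imidazole, DMF) to (R)-tert-butyl(but-3-yn-2-yloxy)dimethylsilane F4. This is deprotonated with EtMgBr in THF and alkylated with bromide 3 under CuCl catalysis to give (R)-{[5-(3,4-bis(benzyloxy)phenyl)pent-3-yn-2-yl]oxy}(tert-butyl)dimethylsilane F5. Desilylation with Bu4NF in THF then gives 5.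

Step 7. Ozone may over-oxidise the electron-rich arene rings or the benzylic ether CH2 groups before the alkene is consumed, or the centre next to the transient aldehyde may epimerise. The fallback uses osmium-catalysed dihydroxylation with periodate cleavage on the ester in place of ozone; it sets out from 11 and returns at 14. Acid 11 is methylated (MeI, K2CO3, DMF) to methyl (2R,3S,E)-3-[3,4-bis(benzyloxy)benzyl]-2-(3,4-dimethoxybenzyl)hex-4-enoate F6. Cleavage with OsO4 (cat.), NaIO4 and 2,6-lutidine in dioxane/water gives methyl (2R,3R)-3-[3,4-bis(benzyloxy)benzyl]-2-(3,4-dimethoxybenzyl)-4-oxobutanoate F7. Immediate reduction with NaBH4 in MeOH at 0 °C gives methyl (2R,3R)-3-[3,4-bis(benzyloxy)benzyl]-2-(3,4-dimethoxybenzyl)-4-hydroxybutanoate F8, which closes with catalytic p-TsOH to lactone 14.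

**Further compounds**
F1 | step 6 | ethyl (R,E)-3-[3,4-bis(benzyloxy)benzyl]hex-4-enoate | C/C=C/[C@H](Cc1ccc(OCc2ccccc2)c(OCc2ccccc2)c1)CC(=O)OCC
F2 | step 6 | ethyl (R)-3-[3,4-bis(benzyloxy)benzyl]-4-hydroxybutanoate | OC[C@H](Cc1ccc(OCc2ccccc2)c(OCc2ccccc2)c1)CC(=O)OCC
F3 | step 6 | (R)-4-[3,4-bis(benzyloxy)benzyl]dihydrofuran-2(3H)-one | O=C1C[C@@H](Cc2ccc(OCc3ccccc3)c(OCc3ccccc3)c2)CO1
F4 | step 3 | (R)-tert-butyl(but-3-yn-2-yloxy)dimethylsilane | C[C@@H](O[Si](C)(C)C(C)(C)C)C#C
F5 | step 3 | (R)-{[5-(3,4-bis(benzyloxy)phenyl)pent-3-yn-2-yl]oxy}(tert-butyl)dimethylsilane | C[C@@H](O[Si](C)(C)C(C)(C)C)C#CCc1ccc(OCc2ccccc2)c(OCc2ccccc2)c1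
F6 | step 7 | methyl (2R,3S,E)-3-[3,4-bis(benzyloxy)benzyl]-2-(3,4-dimethoxybenzyl)hex-4-enoate | C/C=C/[C@H](Cc1ccc(OCc2ccccc2)c(OCc2ccccc2)c1)[C@@H](Cc1ccc(OC)c(OC)c1)C(=O)OC
F7 | step 7 | methyl (2R,3R)-3-[3,4-bis(benzyloxy)benzyl]-2-(3,4-dimethoxybenzyl)-4-oxobutanoate | O=C[C@H](Cc1ccc(OCc2ccccc2)c(OCc2ccccc2)c1)[C@@H](Cc1ccc(OC)c(OC)c1)C(=O)OC
F8 | step 7 | methyl (2R,3R)-3-[3,4-bis(benzyloxy)benzyl]-2-(3,4-dimethoxybenzyl)-4-hydroxybutanoate | OC[C@H](Cc1ccc(OCc2ccccc2)c(OCc2ccccc2)c1)[C@@H](Cc1ccc(OC)c(OC)c1)C(=O)OC
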